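Two flasks, one charge. Oak and birch hold the same mixture and differ in how long they stand.

- oak: free monomer 0.85 M; initiator 5 mol%; time 40 min
- birch: free monomer 0.85 M; initiator 5 mol%; time 12 min

    monomer in chains → over-reaction product (k1 = 7.6 × 10⁻⁶ s⁻¹)
    free monomer + living end → monomer in chains + living end, rate k2*[living end]*[free monomer] (k2 = 0.33 M⁻¹ s⁻¹)
    free monomer + initiator → living end + monomer in chains (k3 = 0.029 M⁻¹ s⁻¹)
    monomer in chains + living end → free monomer + living end, rate k4*[living end] as long as [monomer in chains] is above zero (k4 = 0.015 s⁻¹)

- the average divides the monomer in chains by the number of chains begun, living and dead together
- run time (oak): 40 min

1. which of the two ends with the longer chains by the average number of monomer units in a chain (chains begun, living or dead) ("neither" if they lie within 10%) (oak / birch / neither)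
2. average number of monomer units in a chain (chains begun, living or dead) at the end, oak
3. average number of monomer units in a chain (chains begun, living or dead) at the end, birch

We start with free monomer. A living end takes it up at a rate proportional to the free monomer concentration, and, as long as monomer in chains is above zero, gives it back at a rate that does not depend on how much monomer is in chains. The living end stands in both rates and cancels, so the two balance at a level of 0.0455 M, the equilibrium monomer concentration. With the whole charge as living ends, free monomer has a half-life of 0.824 min, and at the start initiator has one of 0.469 min. Because both are shorter than birch's 12 min, we take both flasks to reach that level.

This gives our one quantity, the plateau length 18.9: the monomer left for chains with free monomer at its level, divided by the chains the initiator charge can begin. We expect it to overcount chains a little, more in birch, because at the level initiator decays more slowly than at the start, with a half-life of 8.76 min, and birch gives it less time.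

Monomer in chains also decays by first order to over-reaction product, and with free monomer at its level that integrates to a surviving fraction of exp(−rate constant × time). By this estimate oak loses 1.81% of its chained monomer and birch 0.546%. We reckon 18.6 for oak and 18.8 for birch. These differ by less than 10%, so our answer is neither.

The forecast gives 18.7 for oak, 19.5 for birch, and neither, saying “Both runs therefore end near equilibrium”. Its birch figure stands above ours.

The simulation gives 18.7 for oak and 19.5 for birch, so the answer is neither; the plateau length we reckoned was 18.9. In birch at 12.0 min, monomer in chains is made at 0.992 of the rate at which it is used up, each step taken net, having been made 6.19 times faster at 2.15 min. At 12.0 min in birch, it returns to free monomer 100 times faster than it turns into over-reaction product. A neighbouring flask, the same as birch but with 3 mol% of initiator, has a plateau length of 31.6, and its average number of monomer units in a chain ends at 31.6.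

The constants used here belong to no real substance; the run is a simulation.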